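**Remark on the chemistry (assumption).** The aldol in step 5 is taken to be unselective at the carbinol carbon. Compounds 13 and 14 are therefore written as pairs of epimers at that one centre (left undefined in their SMILES), and the route uses both epimers. Target ring atoms are numbered O1, C2, C3 (benzyl-bearing), C4 (carbinol-bearing), C5. Lactone intermediates use lactone locants (C2 carbonyl, C3, C4, C5 acetal): lactone C4 becomes target C3, lactone C3 becomes target C4, lactone C5 becomes target C2 and lactone C2 becomes target C5. Ar = 4-benzyloxy-3,5-dimethoxyphenyl; Men = (1R,2S,5R)-2-isopropyl-5-methylcyclohexyl.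

## The problem

The target 21 is a trans-3,4-disubstituted tetrahydrofuran: C3 (R) carries a 4-hydroxy-3,5-dimethoxybenzyl group and C4 (R) carries an (S)-configured aryl(hydroxy)methyl group with the same aryl ring. C2 and C5 are plain methylenes on either side of O1, so the ring offers no functional handle and the three contiguous stereocentres must be built on a more oxidised precursor. C3 and C4 can control each other through a ring, since trans is both the kinetic and the thermodynamic arrangement. The carbinol carbon lies outside the ring and can be steered from C4 only while a second donor, a carbonyl at C5, is available for chelation. The carbinol is a para-hydroxybenzylic alcohol on an electron-rich ring: it ionises to a quinone methide under acid, it is open to hydrogenolysis, and its oxygen can compete in any ring closure to give the isomeric 2-aryl tetrahydrofuran. The two aryl groups are identical and both benzylic carbons sit at or below the aldehyde oxidation level, so both can come from syringaldehyde. The enabling feature is that, once C5 is raised to a lactone carbonyl and C2 to an acetal carbon, C3 and C4 are the β- and α-carbons of a butenolide. The benzylic carbon on C3 can then arrive as an acyl-anion equivalent by conjugate addition and the carbinol on C4 by aldol trapping of the enolate, while a chiral alkoxy group on the acetal carbon fixes the absolute configuration.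

## Retrosynthesis

**Protecting groups (21 ⇐ 20 ⇐ 19).** The two phenol O–H bonds are traced back to benzyl ethers and the carbinol O–H to a tert-butyldimethylsilyl ether. Benzyl ethers survive organolithium, hydride and nickel reagents and leave under neutral hydrogenolysis. The silyl ether keeps the carbinol oxygen out of the ring closure and leaves with fluoride. Acid-labile groups were rejected because of the quinone methide problem. The forward steps must remove both groups without ionising or reducing the benzylic C–O bond.

**Ring C–O bond (19 ⇐ 18).** Cutting O1–C2 (equivalently O1–C5) gives the 1,4-diol 18. This cut is preferred over a ring C–C cut because it touches no stereocentre, and over acid-catalysed cyclodehydration because a Mitsunobu closure needs no cation. Either primary hydroxyl may be activated, since both give the same ring. The precursor is acyclic with the three stereocentres already in place.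

**Oxidation level of C2 and C5 (18 ⇐ 17).** Both CH2OH groups are traced back to a γ-alkoxy-γ-lactone: C5 as the lactone carbonyl and C2 as a menthyl acetal carbon. LiAlH4 must reduce both carbons in one operation and release the auxiliary, without epimerising the adjacent centres.

**Carbinol centre and latent methylene (17 ⇐ 16 ⇐ 15 ⇐ 14 ⇐ 13).** The carbinol C–H bond is cut back to ketone 15, so that the centre is set by a chelation-controlled reduction using the lactone carbonyl as second donor. Ketone 15 comes from oxidation of alcohol 14, which makes the carbinol selectivity of the earlier C–C bond formation irrelevant. The benzylic CH2 on lactone C4 is traced back to a 1,3-dithiane in 13, a latent methylene as well as an acyl-anion carrier. The forward steps are desulfurisation, oxidation, reduction and silylation.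

**Key disconnection (13 ⇐ 4 + 10 + 2).** The bond from the benzylic carbon to lactone C4 and the bond from lactone C3 to the carbinol carbon are cut together. This leads to lithiated dithiane 4, the enantiopure butenolide 10 and aldehyde 2. Making the two bonds separately on a preformed β-benzyl lactone would cost steps and would lose the steric relay from the dithiane. The precursors are an aryl dithiane, a five-carbon acetal and an aldehyde. The forward reaction must give 1,4-addition, then trans,trans diastereoselection over the two new ring centres.

**Building blocks (4 ⇐ 2 + 3; 2 ⇐ 1; 10 ⇐ 7 + 8; 7 ⇐ 5).** Dithiane 4 is the dithioacetal of aldehyde 2 with propane-1,3-dithiol 3, and 2 is benzylated syringaldehyde 1. Both aryl groups therefore come from one aldehyde. Butenolide 10 is the menthyl acetal of 5-hydroxy-2(5H)-furanone 7 with (−)-menthol 8, and 7 is the photooxygenation product of furfural 5. The acetal epimers interconvert under acid, so crystallisation can funnel the material into the (5R) epimer.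

## Roads not taken

**Alternative 1:** The cut is the ring C2–C3 bond. The phenylselenomethyl ether A1 of an (E)-homoallylic alcohol, already carrying C4 and the silylated carbinol, would be converted by a tin hydride chain into an alkoxymethyl radical. This closes 5-exo-trig onto the styrene to give A2, which is identical with 19 of the chosen route.
- Merits: the ring forms at its final oxidation level, without the reduce-and-reclose detour, and A2 is two deprotections from the target. The benzylic radical formed on closure makes the addition fast and regioselective.
- Weak points: C3 is created under kinetic control in a chair-like transition state, with the C4 substituent as the only control element. For a radical of this substitution pattern the trans preference is usually moderate, and the chain oxygen changes the geometry further. A cis isomer would be hard to separate from A2. A1 also needs C4 and the carbinol set beforehand by a separate asymmetric aldol, plus a styrene construction and selenium and tin reagents.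
- Comparison: this road is better in the end game. The chosen plan sets against that a C3 centre fixed by steric relay from a neighbour as large as a dithiane, absolute configuration from a recrystallised auxiliary, and no gain in length once A1 is counted.

**Alternative 2:** The cuts are C2–C3 and C4–C5. The parent carbonyl ylide, released by fluoride from chloromethyl trimethylsilylmethyl ether A4, would add across the E-enoyl imide A3, used as whichever enantiomer delivers the (3R,4R) ring, to give the trans cycloadduct A5.
- Merits: the ring and both methylenes arrive in one step, the trans geometry is copied from the E-alkene, and no ring carbon needs redox adjustment. Because the ring is closed before the carbinol exists, the carbinol never needs protection against a competing closure. This is a real advantage over the chosen plan, which spends steps on silylation, reduction and reclosure.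
- Weak points: the unstabilised ylide is a very reactive dipole and the oxazolidinone stereocentre is remote from the reacting β-carbon. Fluoride conditions exclude a chelating Lewis acid, so facial control and hence absolute configuration are doubtful. A3 is a γ-aryl crotonyl system whose double bond tends to move into conjugation with the arene under basic conditions. A5 still lacks the second aryl group; it must be attached at the imide carbon and the carbinol then set by a reduction with only the ring oxygen as a chelation partner.
- Comparison: this road is more convergent in ring construction and lighter in protecting groups. The chosen plan offers secure relative and absolute control at C3 and C4, one aldehyde for both aryl groups, and a lactone carbonyl as chelation handle for the carbinol.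

**Alternative 3:** The cut is the O1–C2 bond, formed by oxygen insertion. The prochiral cyclobutanone A6 would undergo an enantioselective Baeyer–Villiger oxidation (peroxide under a chiral Brønsted acid, or a monooxygenase) to lactone A7, which carries target C3.
- Merits: the step is catalytic, needs no stoichiometric auxiliary, leaves no acetal carbon to reduce later and has high atom economy. An enzyme could in principle deliver very high enantiomeric purity.
- Weak points: the step forms one C–O bond and one stereocentre only. The arene is one methylene away from the ring, so the two enantiotopic migrating bonds differ little and selectivity is expected to be harder to secure than for a 3-aryl cyclobutanone. The electron-rich arene must tolerate peroxide and acid. A6 itself takes several steps. The bond from C4 to the carbinol carbon still needs a separate lactone aldol with aldehyde 2, with the same carbinol problem and the same reduction and reclosure as in the chosen plan.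
- Comparison: this road is better in atom economy and avoids the auxiliary. The chosen plan forms both C–C bonds and both ring stereocentres in one flask, and its enantiopurity rests on a crystalline acetal, not on a catalyst's selectivity.

Key step: step 5

## Route

Step 1
Reactants: 1 syringaldehyde (4-hydroxy-3,5-dimethoxybenzaldehyde)
Product: 2 4-benzyloxy-3,5-dimethoxybenzaldehyde
Conditions: BnBr, K2CO3, DMF, 60 °C
Reagents that add atoms: benzyl bromide, BrCc1ccccc1
Why: Williamson ether synthesis on an acidic para-formyl phenol; the benzyl ether is the one phenol protecting group that tolerates every later reagent and leaves under neutral conditions.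

Step 2
Reactants: 2 4-benzyloxy-3,5-dimethoxybenzaldehyde; 3 propane-1,3-dithiol
Product: 4 2-(4-benzyloxy-3,5-dimethoxyphenyl)-1,3-dithiane
Conditions: BF3·OEt2 (cat.), CH2Cl2, 0 °C → rt
Reagents that add atoms: none
Why: Lewis acid catalysed dithioacetalisation of an aromatic aldehyde; the aryl benzyl ether is stable to catalytic BF3·OEt2 at this temperature.

Step 3
Reactants: 5 furfural
Product: 7 5-hydroxy-2(5H)-furanone (racemic), via furfural endoperoxide 6 (not isolated)
Conditions: O2, hν (visible), rose bengal (cat.), MeOH, rt
Reagents that add atoms: dioxygen, O=O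
Why: Dye-sensitised singlet-oxygen [4+2] cycloaddition to the furan gives endoperoxide 6, whose methanolysis expels the formyl carbon as methyl formate and leaves the hydroxybutenolide; this is the standard photooxygenation of furfural.

Step 4
Reactants: 7 5-hydroxy-2(5H)-furanone; 8 (−)-menthol
Product: 10 (5R)-5-[(1R,2S,5R)-menthyloxy]-2(5H)-furanone, via C5-epimeric menthyl acetal mixture 9 (not isolated)
Conditions: CSA (cat.), toluene, reflux, Dean–Stark; crystallisation from petroleum ether, mother liquor re-equilibrated with CSA and recrystallised
Reagents that add atoms: none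
Why: Acid-catalysed acetalisation of the pseudo-acid gives both C5 epimers, which interconvert under acid; the (5R) epimer is the crystalline one, so crystallisation with recycling of the mother liquor (crystallisation-induced diastereomer transformation) should deliver 10 as a single stereoisomer, with C5 set by crystal selection against the menthyl group.

Step 5
Reactants: 4 2-(4-benzyloxy-3,5-dimethoxyphenyl)-1,3-dithiane; 10 (5R)-5-[(1R,2S,5R)-menthyloxy]-2(5H)-furanone; 2 4-benzyloxy-3,5-dimethoxybenzaldehyde
Product: 13 (3S,4R,5R)-3-[Ar(hydroxy)methyl]-4-(2-Ar-1,3-dithian-2-yl)-5-(Men-oxy)dihydrofuran-2(3H)-one as both carbinol epimers, via 2-lithio-2-aryl-1,3-dithiane 11 (not isolated), via lithium lactone enolate 12 (not isolated)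
Conditions: n-BuLi, THF, −78 °C; then 10, −78 °C; then 2, −78 °C; aq. NH4Cl at −78 °C
Reagents that add atoms: none
Why: n-BuLi removes the C2 proton of dithiane 4 to give the sulfur- and aryl-stabilised anion 11, a soft acyl-anion equivalent that adds to butenolide 10 in a Michael (1,4) fashion and not at the lactone carbonyl. The anion approaches lactone C4 on the face opposite the C5 menthyloxy group, so C4 (R) is set trans to the acetal substituent by the (5R) centre. The lithium enolate 12 is trapped in the same flask by aldehyde 2 in an aldol addition at lactone C3; the aldehyde enters anti to the very large dithianyl group, so C3 (S) is set trans to C4 by the centre created just before. Two C–C bonds (benzylic carbon to C4, C3 to carbinol carbon) and the two ring stereocentres are formed, no ring is closed, and every carbon of the target is then in place. The closest known reaction type is the tandem conjugate addition–aldol reaction of 2-lithio-2-aryl-1,3-dithianes with 5-alkoxy-2(5H)-furanones. The step needs 1,4- over 1,2-regioselectivity, secured by the delocalised dithiane anion and the doubly activated enoate, and trans,trans diastereoselectivity, secured by the relay from the acetal centre to C4 and from C4 to C3. The carbinol centre comes from a lactone enolate of fixed geometry and an aromatic aldehyde without a dependable preference and is not relied on, since both epimers converge on ketone 15 in step 7. Quenching at −78 °C keeps the aldolate from reverting.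

Step 6
Reactants: 13 aldol adduct (both carbinol epimers)
Product: 14 (3S,4R,5R)-4-(4-benzyloxy-3,5-dimethoxybenzyl)-3-[Ar(hydroxy)methyl]-5-(Men-oxy)dihydrofuran-2(3H)-one as both carbinol epimers
Conditions: NiCl2·6H2O, NaBH4, MeOH/THF, 0 °C → rt
Reagents that add atoms: none
Why: Reductive desulfurisation of a benzylic dithioacetal with nickel boride made in the flask turns the dithiane carbon into the benzylic CH2; aryl benzyl ethers, the lactone and the acetal are inert to this reagent at low temperature, and no stereocentre is touched.

Step 7
Reactants: 14 desulfurised aldol lactone (both carbinol epimers)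
Product: 15 (3S,4R,5R)-3-(4-benzyloxy-3,5-dimethoxybenzoyl)-4-(4-benzyloxy-3,5-dimethoxybenzyl)-5-(Men-oxy)dihydrofuran-2(3H)-one
Conditions: Dess–Martin periodinane, CH2Cl2, 0 °C → rt
Reagents that add atoms: none
Why: Dess–Martin oxidation of a secondary benzylic alcohol; both epimers give the same β-keto lactone, and lactone C3, now acidic, stays trans to the C4 benzyl group because that is the thermodynamic arrangement.

Step 8
Reactants: 15 β-keto lactone
Product: 16 (3S,4R,5R)-3-[(S)-Ar(hydroxy)methyl]-4-(4-benzyloxy-3,5-dimethoxybenzyl)-5-(Men-oxy)dihydrofuran-2(3H)-one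
Conditions: Zn(BH4)2, Et2O/CH2Cl2, −20 °C; aq. NH4Cl
Reagents that add atoms: none
Why: Chelation-controlled reduction of an α-substituted β-keto ester type substrate: zinc bridges the ketone and lactone carbonyl oxygens, the ketone face on the side of the C3 hydrogen is open while the other is blocked by C4 and its benzyl group, and hydride delivery on the open face should give the syn (erythro) β-hydroxy lactone, which is the (S)-carbinol.

Step 9
Reactants: 16 (S)-carbinol lactone
Product: 17 (3S,4R,5R)-3-[(S)-Ar(tert-butyldimethylsilyloxy)methyl]-4-(4-benzyloxy-3,5-dimethoxybenzyl)-5-(Men-oxy)dihydrofuran-2(3H)-one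
Conditions: TBSOTf, 2,6-lutidine, CH2Cl2, −78 → 0 °C
Reagents that add atoms: tert-butyldimethylsilyl trifluoromethanesulfonate, CC(C)(C)[Si](C)(C)OS(=O)(=O)C(F)(F)F
Why: Silyl triflate with a hindered pyridine base silylates hindered secondary alcohols at low temperature without disturbing the acetal; the silyl ether keeps the carbinol oxygen out of the later ring closure.

Step 10
Reactants: 17 silylated lactone
Product: 18 (2R,3R)-2-[(S)-Ar(tert-butyldimethylsilyloxy)methyl]-3-(4-benzyloxy-3,5-dimethoxybenzyl)butane-1,4-diol
Conditions: LiAlH4, THF, 0 °C; NaOH/H2O work-up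
Reagents that add atoms: none
Why: LiAlH4 reduces the lactone carbonyl to CH2OH and thereby frees the hemiacetal at the acetal carbon, which collapses to an aldehyde with loss of menthol and is reduced in turn; the transient aldehydes are reduced faster than they enolise, so both ring-derived stereocentres are retained, and 0 °C guards against silyl migration.

Step 11
Reactants: 18 silylated 1,4-diol
Product: 19 (3R,4R)-3-(4-benzyloxy-3,5-dimethoxybenzyl)-4-[(S)-Ar(tert-butyldimethylsilyloxy)methyl]tetrahydrofuran
Conditions: PPh3, DIAD, THF, 0 °C → rt
Reagents that add atoms: none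
Why: Mitsunobu cyclodehydration of a 1,4-diol: one primary hydroxyl is activated as the alkoxyphosphonium ion and displaced by the other in a 5-exo-tet closure; either activation gives the same ring and no stereocentre takes part.

Step 12
Reactants: 19 silylated tetrahydrofuran
Product: 20 (S)-(4-benzyloxy-3,5-dimethoxyphenyl)[(3R,4R)-4-(4-benzyloxy-3,5-dimethoxybenzyl)tetrahydrofuran-3-yl]methanol
Conditions: TBAF, THF, 0 °C → rt; aq. NH4Cl
Reagents that add atoms: none
Why: Fluoride-mediated desilylation proceeds at silicon under non-acidic conditions, so the benzylic C–O bond is neither ionised nor inverted.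

Step 13
Reactants: 20 bis-benzyl ether
Product: 21 (S)-(4-hydroxy-3,5-dimethoxyphenyl)[(3R,4R)-4-(4-hydroxy-3,5-dimethoxybenzyl)tetrahydrofuran-3-yl]methanol (target)
Conditions: H2 (1 atm), Pd/C, EtOAc, rt
Reagents that add atoms: none
Why: Hydrogenolysis of aryl benzyl ethers over Pd/C in a neutral, non-protic solvent is much faster than cleavage of a benzylic C–OH bond, which needs acid or prolonged exposure, so the carbinol and its configuration should be kept.

## Compound list

1 | syringaldehyde (4-hydroxy-3,5-dimethoxybenzaldehyde) | COc1cc(C=O)cc(OC)c1O | starting material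
2 | 4-benzyloxy-3,5-dimethoxybenzaldehyde | COc1cc(C=O)cc(OC)c1OCc1ccccc1 | intermediate
3 | propane-1,3-dithiol | SCCCS | starting material
4 | 2-(4-benzyloxy-3,5-dimethoxyphenyl)-1,3-dithiane | COc1cc(C2SCCCS2)cc(OC)c1OCc1ccccc1 | intermediate
5 | furfural (furan-2-carbaldehyde) | O=Cc1ccco1 | starting material
6 | furfural endoperoxide (2,3,7-trioxabicyclo[2.2.1]hept-5-ene-1-carbaldehyde, racemic) | O=CC12OOC(C=C1)O2 | intermediate (not isolated)
7 | 5-hydroxy-2(5H)-furanone (racemic) | O=C1C=CC(O)O1 | intermediate
8 | (−)-menthol, (1R,2S,5R)-2-isopropyl-5-methylcyclohexanol | C[C@@H]1CC[C@H]([C@@H](C1)O)C(C)C | starting material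
9 | 5-[(1R,2S,5R)-2-isopropyl-5-methylcyclohexyloxy]-2(5H)-furanone, both C5 epimers | O=C1C=CC(O[C@@H]2C[C@H](C)CC[C@H]2C(C)C)O1 | intermediate (not isolated)
10 | (5R)-5-[(1R,2S,5R)-2-isopropyl-5-methylcyclohexyloxy]-2(5H)-furanone | O=C1C=C[C@H](O[C@@H]2C[C@H](C)CC[C@H]2C(C)C)O1 | intermediate
11 | 2-(4-benzyloxy-3,5-dimethoxyphenyl)-2-lithio-1,3-dithiane | [Li]C1(SCCCS1)c1cc(OC)c(OCc2ccccc2)c(OC)c1 | intermediate (not isolated)
12 | lithium enolate of (4R,5R)-4-[2-(4-benzyloxy-3,5-dimethoxyphenyl)-1,3-dithian-2-yl]-5-[(1R,2S,5R)-menthyloxy]dihydrofuran-2(3H)-one | [Li]OC1=C[C@@H](C2(SCCCS2)c2cc(OC)c(OCc3ccccc3)c(OC)c2)[C@H](O[C@@H]2C[C@H](C)CC[C@H]2C(C)C)O1 | intermediate (not isolated)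
13 | (3S,4R,5R)-3-[(4-benzyloxy-3,5-dimethoxyphenyl)(hydroxy)methyl]-4-[2-(4-benzyloxy-3,5-dimethoxyphenyl)-1,3-dithian-2-yl]-5-[(1R,2S,5R)-menthyloxy]dihydrofuran-2(3H)-one, both epimers at the carbinol carbon | COc1cc(C2(SCCCS2)[C@H]3[C@H](O[C@@H]4C[C@H](C)CC[C@H]4C(C)C)OC(=O)[C@@H]3C(O)c3cc(OC)c(OCc4ccccc4)c(OC)c3)cc(OC)c1OCc1ccccc1 | intermediate
14 | (3S,4R,5R)-4-(4-benzyloxy-3,5-dimethoxybenzyl)-3-[(4-benzyloxy-3,5-dimethoxyphenyl)(hydroxy)methyl]-5-[(1R,2S,5R)-menthyloxy]dihydrofuran-2(3H)-one, both epimers at the carbinol carbon | COc1cc(C[C@H]2[C@H](O[C@@H]3C[C@H](C)CC[C@H]3C(C)C)OC(=O)[C@@H]2C(O)c2cc(OC)c(OCc3ccccc3)c(OC)c2)cc(OC)c1OCc1ccccc1 | intermediate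
15 | (3S,4R,5R)-3-(4-benzyloxy-3,5-dimethoxybenzoyl)-4-(4-benzyloxy-3,5-dimethoxybenzyl)-5-[(1R,2S,5R)-menthyloxy]dihydrofuran-2(3H)-one | COc1cc(C[C@H]2[C@H](O[C@@H]3C[C@H](C)CC[C@H]3C(C)C)OC(=O)[C@@H]2C(=O)c2cc(OC)c(OCc3ccccc3)c(OC)c2)cc(OC)c1OCc1ccccc1 | intermediate
16 | (3S,4R,5R)-4-(4-benzyloxy-3,5-dimethoxybenzyl)-3-[(S)-(4-benzyloxy-3,5-dimethoxyphenyl)(hydroxy)methyl]-5-[(1R,2S,5R)-menthyloxy]dihydrofuran-2(3H)-one | COc1cc(C[C@H]2[C@H](O[C@@H]3C[C@H](C)CC[C@H]3C(C)C)OC(=O)[C@@H]2[C@H](O)c2cc(OC)c(OCc3ccccc3)c(OC)c2)cc(OC)c1OCc1ccccc1 | intermediate
17 | (3S,4R,5R)-4-(4-benzyloxy-3,5-dimethoxybenzyl)-3-[(S)-(4-benzyloxy-3,5-dimethoxyphenyl)(tert-butyldimethylsilyloxy)methyl]-5-[(1R,2S,5R)-menthyloxy]dihydrofuran-2(3H)-one | COc1cc(C[C@H]2[C@H](O[C@@H]3C[C@H](C)CC[C@H]3C(C)C)OC(=O)[C@@H]2[C@H](O[Si](C)(C)C(C)(C)C)c2cc(OC)c(OCc3ccccc3)c(OC)c2)cc(OC)c1OCc1ccccc1 | intermediate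
18 | (2R,3R)-2-[(S)-(4-benzyloxy-3,5-dimethoxyphenyl)(tert-butyldimethylsilyloxy)methyl]-3-(4-benzyloxy-3,5-dimethoxybenzyl)butane-1,4-diol | COc1cc(C[C@@H](CO)[C@H](CO)[C@H](O[Si](C)(C)C(C)(C)C)c2cc(OC)c(OCc3ccccc3)c(OC)c2)cc(OC)c1OCc1ccccc1 | intermediate
19 | (3R,4R)-3-(4-benzyloxy-3,5-dimethoxybenzyl)-4-[(S)-(4-benzyloxy-3,5-dimethoxyphenyl)(tert-butyldimethylsilyloxy)methyl]tetrahydrofuran | COc1cc(C[C@H]2COC[C@@H]2[C@H](O[Si](C)(C)C(C)(C)C)c2cc(OC)c(OCc3ccccc3)c(OC)c2)cc(OC)c1OCc1ccccc1 | intermediate
20 | (S)-(4-benzyloxy-3,5-dimethoxyphenyl)[(3R,4R)-4-(4-benzyloxy-3,5-dimethoxybenzyl)tetrahydrofuran-3-yl]methanol | COc1cc(C[C@H]2COC[C@@H]2[C@H](O)c2cc(OC)c(OCc3ccccc3)c(OC)c2)cc(OC)c1OCc1ccccc1 | intermediate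
21 | (S)-(4-hydroxy-3,5-dimethoxyphenyl)[(3R,4R)-4-(4-hydroxy-3,5-dimethoxybenzyl)tetrahydrofuran-3-yl]methanol | COc1cc(C[C@H]2COC[C@@H]2[C@H](O)c2cc(OC)c(O)c(OC)c2)cc(OC)c1O | target

## Step count and least certain steps

Total: 13 steps. Longest linear sequence: 11 steps from syringaldehyde 1 (steps 1, 2 and 5 to 13). The furanone branch (steps 3 and 4) joins at step 5.

**Step 5 (key step).** The most likely failure is incomplete trapping of the hindered enolate 12, or reversal of the aldol before the quench, so that the protonated Michael adduct is isolated. A second risk is direct addition of unreacted anion 11 to aldehyde 2 if the conjugate addition is not complete when the aldehyde is added. The fallback separates the two bond formations. It sets out from 4 and 10: the conjugate addition is quenched with NH4Cl to give the Michael adduct (4R,5R)-4-[2-(4-benzyloxy-3,5-dimethoxyphenyl)-1,3-dithian-2-yl]-5-menthyloxydihydrofuran-2(3H)-one F1. After purification, F1 is converted fully into its enolate with LDA in THF at −78 °C and treated with aldehyde 2, with no dithiane anion left to compete. This returns to the route at 13.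

**Step 8.** The most likely failure is poor facial selectivity, either because the alkoxy oxygens compete for zinc and the bridging chelate is not the reacting species, or because enolisation of the β-keto lactone consumes hydride and lets the unchelated ketone react. The fallback replaces substrate control by catalyst control: asymmetric transfer hydrogenation of the aryl ketone 15 with RuCl(p-cymene)[(S,S)-TsDPEN] and HCO2H/Et3N. By the usual sense of induction for aryl alkyl ketones this should deliver the (S)-carbinol, and any epimerisation at lactone C3 under these conditions leads back to the trans arrangement. It sets out from 15, returns at 16 and makes no new compound.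

**Step 6.** The most likely failure is retro-aldol fragmentation of the free β-hydroxy lactone in the basic borohydride medium, or C–S cleavage that stops after the first sulfur. The fallback removes sulfur before the carbinol exists. It sets out from 4 and 10 and passes through the Michael adduct F1 described above. F1 is desulfurised with NiCl2·6H2O/NaBH4 (or Raney Ni) to (4R,5R)-4-(4-benzyloxy-3,5-dimethoxybenzyl)-5-menthyloxydihydrofuran-2(3H)-one F2. The lithium enolate of F2 (LDA, THF, −78 °C) is added to aldehyde 2, anti to the C4 benzyl group. This returns to the route at 14.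

**Step 13.** The most likely failure is over-reduction: hydrogenolysis of the benzylic C–OH bond, which becomes easier once the para-phenol is free. The fallback changes the order of deprotection. It sets out from 19: the benzyl ethers are hydrogenolysed (H2, Pd/C, EtOAc) while the carbinol is still shielded as its silyl ether, giving (3R,4R)-3-(4-hydroxy-3,5-dimethoxybenzyl)-4-[(S)-(4-hydroxy-3,5-dimethoxyphenyl)(tert-butyldimethylsilyloxy)methyl]tetrahydrofuran F3. F3 is then desilylated with TBAF buffered with AcOH in THF. This returns to the route at the target 21.

## Further compounds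

F1 | step 5 | (4R,5R)-4-[2-(4-benzyloxy-3,5-dimethoxyphenyl)-1,3-dithian-2-yl]-5-[(1R,2S,5R)-menthyloxy]dihydrofuran-2(3H)-one | COc1cc(C2(SCCCS2)[C@H]3[C@H](O[C@@H]4C[C@H](C)CC[C@H]4C(C)C)OC(=O)C3)cc(OC)c1OCc1ccccc1
F0 | step 8 | none | none
F2 | step 6 | (4R,5R)-4-(4-benzyloxy-3,5-dimethoxybenzyl)-5-[(1R,2S,5R)-menthyloxy]dihydrofuran-2(3H)-one | COc1cc(C[C@H]2[C@H](O[C@@H]3C[C@H](C)CC[C@H]3C(C)C)OC(=O)C2)cc(OC)c1OCc1ccccc1
F3 | step 13 | (3R,4R)-3-(4-hydroxy-3,5-dimethoxybenzyl)-4-[(S)-(4-hydroxy-3,5-dimethoxyphenyl)(tert-butyldimethylsilyloxy)methyl]tetrahydrofuran | COc1cc(C[C@H]2COC[C@@H]2[C@H](O[Si](C)(C)C(C)(C)C)c2cc(OC)c(O)c(OC)c2)cc(OC)c1O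
A1 | alternative 1 | phenylselenomethyl ether of (E,2R)-4-(4-benzyloxy-3,5-dimethoxyphenyl)-2-[(S)-(4-benzyloxy-3,5-dimethoxyphenyl)(tert-butyldimethylsilyloxy)methyl]but-3-en-1-ol | COc1cc(/C=C/[C@H](COC[Se]c2ccccc2)[C@H](O[Si](C)(C)C(C)(C)C)c2cc(OC)c(OCc3ccccc3)c(OC)c2)cc(OC)c1OCc1ccccc1
A2 | alternative 1 | (3R,4R)-3-(4-benzyloxy-3,5-dimethoxybenzyl)-4-[(S)-(4-benzyloxy-3,5-dimethoxyphenyl)(tert-butyldimethylsilyloxy)methyl]tetrahydrofuran (identical with 19) | COc1cc(C[C@H]2COC[C@@H]2[C@H](O[Si](C)(C)C(C)(C)C)c2cc(OC)c(OCc3ccccc3)c(OC)c2)cc(OC)c1OCc1ccccc1
A3 | alternative 2 | 4-benzyl-3-[(E)-4-(4-benzyloxy-3,5-dimethoxyphenyl)but-2-enoyl]oxazolidin-2-one (one enantiomer; the structures of A3 and A5 do not show the hand of the auxiliary) | COc1cc(C/C=C/C(=O)N2C(Cc3ccccc3)COC2=O)cc(OC)c1OCc1ccccc1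
A4 | alternative 2 | chloromethyl trimethylsilylmethyl ether | C[Si](C)(C)COCCl
A5 | alternative 2 | 4-benzyl-3-{[(3R,4R)-4-(4-benzyloxy-3,5-dimethoxybenzyl)tetrahydrofuran-3-yl]carbonyl}oxazolidin-2-one | COc1cc(C[C@H]2COC[C@@H]2C(=O)N2C(Cc3ccccc3)COC2=O)cc(OC)c1OCc1ccccc1
A6 | alternative 3 | 3-(4-benzyloxy-3,5-dimethoxybenzyl)cyclobutan-1-one | COc1cc(CC2CC(=O)C2)cc(OC)c1OCc1ccccc1
A7 | alternative 3 | (R)-4-(4-benzyloxy-3,5-dimethoxybenzyl)dihydrofuran-2(3H)-one | COc1cc(C[C@H]2COC(=O)C2)cc(OC)c1OCc1ccccc1
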